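**Plan**

- Retrosynthesis: (a) the three phenols are freed last from tris-silyl ether 14; (b) ring C is cut at C2–C3, back to diazoketone 13, in which C2 is still the OCH2 of a benzyl aryl ether; (c) the O1–CH2 bond is cut to ring A phenol 10 and ring B benzyl alcohol 8; (d) 8 goes back through its CHO carbon and its aryl–geranyl bond to 4-bromo-3-methoxyphenol and geranyl bromide.
- Forward: ring B is geranylated, formylated, silylated and reduced; it is joined to ring A through O1; the acetyl group is turned into a diazoacetyl group; ring C is closed last by C2–C3 bond formation, and only desilylation follows.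
- Enabling feature: the C2 methylene lies between O1 and a ring B carrying oxygen at C2' and C4', so its C–H bonds are strongly hydridic. It is the sixth atom from the carbene carbon C3, and the fifth atom (O1) bears no hydrogen, so a rhodium carbenoid at C3 can only close the six-membered ring C by C–H insertion.
- Stereochemistry: C2 (S) is set in that step by a chiral dirhodium catalyst that selects one of the two enantiotopic C2 hydrogens; the E-alkene is carried in unchanged from geranyl bromide.

Key step: step 8

The enantiomer of Rh2(DOSP)4 in step 8 is chosen by a screen so that the 2S series is formed. TIPS = triisopropylsilyl; geranyl = (2E)-3,7-dimethylocta-2,6-dien-1-yl.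

**Step 1**
Reactants: 1 4-bromo-3-methoxyphenol; 2 geranyl bromide
Product: 5 4-geranyl-3-methoxyphenol, via dilithio phenolate 3 (not isolated), via arylcopper phenolate 4 (not isolated)
Conditions: n-BuLi (2.1 equiv), THF, −78 to −30 °C; CuBr·SMe2 (1.05 equiv), −78 °C; 2, −78 to 0 °C; aq NH4Cl
Reagents that add atoms: none
Why: Deprotonation and bromine–lithium exchange, then transmetalation to monovalent copper, give an aryl copper species that displaces the primary allylic bromide at its unsubstituted terminus (copper-mediated SN2-type allylic coupling), so the E-alkene of 2 is kept and the weakly nucleophilic lithium phenolate oxygen should stay unalkylated.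

**Step 2**
Reactants: 5 4-geranyl-3-methoxyphenol
Product: 6 5-geranyl-2-hydroxy-4-methoxybenzaldehyde
Conditions: MgCl2 (anhydrous), Et3N, (CH2O)n, MeCN, reflux; aq citric acid
Reagents that add atoms: paraformaldehyde (as formaldehyde), C=O
Why: Magnesium-mediated ortho-formylation (Casnati–Skattebøl) delivers formaldehyde within a magnesium phenolate chelate to the free ortho position para to OMe rather than the crowded one between OH and OMe, and hydride transfer to a second formaldehyde gives the aldehyde without touching the alkenes.

**Step 3**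
Reactants: 6 5-geranyl-2-hydroxy-4-methoxybenzaldehyde
Product: 7 5-geranyl-4-methoxy-2-(triisopropylsilyloxy)benzaldehyde
Conditions: TIPSCl, imidazole, DMF, rt
Reagents that add atoms: triisopropylsilyl chloride, CC(C)[Si](Cl)(C(C)C)C(C)C
Why: Imidazole-promoted silylation of a phenol is standard and the base-free, acid-free conditions leave aldehyde and alkenes untouched.

**Step 4**
Reactants: 7 5-geranyl-4-methoxy-2-(triisopropylsilyloxy)benzaldehyde
Product: 8 [5-geranyl-4-methoxy-2-(triisopropylsilyloxy)phenyl]methanol
Conditions: NaBH4, THF/MeOH, 0 °C; aq NH4Cl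
Reagents that add atoms: none
Why: Borohydride reduction of an aryl aldehyde is fast at 0 °C, and the bulky TIPS group should resist migration from the phenol oxygen to the new benzylic oxygen.

**Step 5**
Reactants: 9 2',4',6'-trihydroxyacetophenone (dried)
Product: 10 1-[2-hydroxy-4,6-bis(triisopropylsilyloxy)phenyl]ethanone
Conditions: TIPSCl (2.1 equiv), imidazole, DMF, 0 °C to rt
Reagents that add atoms: triisopropylsilyl chloride, CC(C)[Si](Cl)(C(C)C)C(C)C
Why: Selective silylation: the para hydroxyl and one ortho hydroxyl react, while the last ortho hydroxyl is locked in a hydrogen bond to the acetyl oxygen and should remain free, as in the usual bis-protection of this ketone.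

**Step 6**
Reactants: 8 [5-geranyl-4-methoxy-2-(triisopropylsilyloxy)phenyl]methanol; 10 1-[2-hydroxy-4,6-bis(triisopropylsilyloxy)phenyl]ethanone
Product: 11 1-[2-{[5-geranyl-4-methoxy-2-(triisopropylsilyloxy)phenyl]methoxy}-4,6-bis(triisopropylsilyloxy)phenyl]ethanone
Conditions: PPh3, DIAD, THF, 0 °C to rt
Reagents that add atoms: none
Why: Mitsunobu etherification of an acidic, chelated phenol with a primary, electron-rich benzylic alcohol forms the O1–CH2 bond under neutral conditions that spare the aryl silyl ethers and avoid an unstable dialkoxybenzyl halide.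

**Step 7**
Reactants: 11 the aryl methyl ketone of step 6
Product: 13 2-diazo-1-[2-{[5-geranyl-4-methoxy-2-(triisopropylsilyloxy)phenyl]methoxy}-4,6-bis(triisopropylsilyloxy)phenyl]ethanone, via trifluoromethyl diketone 12 (not isolated)
Conditions: LiN(SiMe3)2, THF, −78 °C; CF3CO2CH2CF3, −78 °C; aq NH4Cl; then MsN3, Et3N, H2O (1 equiv), MeCN, rt
Reagents that add atoms: methanesulfonyl azide, CS(=O)(=O)N=[N+]=[N-] (its two terminal nitrogen atoms stay in 13); 2,2,2-trifluoroethyl trifluoroacetate, O=C(OCC(F)(F)F)C(F)(F)F (its CF3CO group is present in 12 only)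
Why: Regitz-type detrifluoroacetylative diazo transfer: the only enolisable site is the acetyl methyl group, its lithium enolate is trifluoroacetylated, and the activated diketone takes up the diazo group from the sulfonyl azide with loss of the trifluoroacetyl group as the N-acyl sulfonamide.

**Step 8**
Reactants: 13 the diazoketone of step 7
Product: 14 (2S)-2-[5-geranyl-4-methoxy-2-(triisopropylsilyloxy)phenyl]-5,7-bis(triisopropylsilyloxy)-2,3-dihydro-4H-chromen-4-one
Conditions: Rh2(DOSP)4 (dirhodium tetrakis[N-(4-dodecylphenylsulfonyl)prolinate], 1 mol %; the enantiomer that gives (2S)-14), hexanes, 4 Å molecular sieves, 0 °C to rt, slow addition of 13 at high dilution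
Reagents that add atoms: none
Why: The catalyst expels N2 from 13 to give an electrophilic divalent-rhodium carbenoid at C3, which inserts in a concerted, asynchronous three-centre (hydride-transfer-like) way into one C–H bond of the O1–CH2–ring B methylene, forming the C2–C3 bond and releasing the catalyst. The closest known reaction type is the dirhodium-carboxylate-catalysed intramolecular C–H insertion of 2-alkoxyaryl diazomethyl ketones to chroman-4-ones, which has been made enantioselective with arylsulfonylprolinate ligands. Ring C closes by 1,6 C–H insertion through a six-membered transition state; the usually preferred 1,5 mode is not available because the fifth atom is O1 and carries no hydrogen. The new stereocentre C2 comes from the choice between the two enantiotopic hydrogens of the methylene, which is controlled by the chiral prolinate ligand sphere of the catalyst (enantiomer chosen to give 2S). The step needs chemoselectivity for this C–H bond over oxonium-ylide formation at O1, cyclopropanation of the geranyl alkenes and insertion elsewhere. This should be secured by the hydridic C–H bond (alpha to O1 and benzylic to a ring B with oxygen at C2' and C4'), by the low basicity of O1 (conjugated to the acyl-bearing ring A), by silyl groups with no C–H bond within reach of a five- or six-membered transition state, by alkenes reachable only through rings of eleven or more atoms, and by slow addition at high dilution.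

**Step 9**
Reactants: 14 the tris-silylated flavanone of step 8
Product: 15 Kuwanon U, (2S)-2-[5-geranyl-2-hydroxy-4-methoxyphenyl]-5,7-dihydroxy-2,3-dihydro-4H-chromen-4-one
Conditions: HF·pyridine, pyridine, THF, 0 °C to rt; pH 7 buffer
Reagents that add atoms: none
Why: Fluoride-mediated cleavage of the three aryl silyl ethers under buffered, weakly acidic conditions avoids the phenolate-induced ring opening to the chalcone that would scramble C2, and does not touch the geranyl alkenes.

**Compound list**

1 | 4-bromo-3-methoxyphenol | COc1cc(O)ccc1Br | starting material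
2 | geranyl bromide, (2E)-1-bromo-3,7-dimethylocta-2,6-diene | BrC/C=C(\C)CCC=C(C)C | starting material
3 | lithium 4-lithio-3-methoxyphenolate (not isolated) | COc1cc([O-])ccc1[Li].[Li+] | intermediate
4 | lithium 4-cuprio-3-methoxyphenolate, arylcopper species (not isolated) | COc1cc([O-])ccc1[Cu].[Li+] | intermediate
5 | 4-geranyl-3-methoxyphenol | COc1cc(O)ccc1C/C=C(\C)CCC=C(C)C | intermediate
6 | 5-geranyl-2-hydroxy-4-methoxybenzaldehyde | COc1cc(O)c(C=O)cc1C/C=C(\C)CCC=C(C)C | intermediate
7 | 5-geranyl-4-methoxy-2-(triisopropylsilyloxy)benzaldehyde | COc1cc(O[Si](C(C)C)(C(C)C)C(C)C)c(C=O)cc1C/C=C(\C)CCC=C(C)C | intermediate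
8 | [5-geranyl-4-methoxy-2-(triisopropylsilyloxy)phenyl]methanol | COc1cc(O[Si](C(C)C)(C(C)C)C(C)C)c(CO)cc1C/C=C(\C)CCC=C(C)C | intermediate
9 | 2',4',6'-trihydroxyacetophenone | CC(=O)c1c(O)cc(O)cc1O | starting material
10 | 1-[2-hydroxy-4,6-bis(triisopropylsilyloxy)phenyl]ethanone | CC(=O)c1c(O)cc(O[Si](C(C)C)(C(C)C)C(C)C)cc1O[Si](C(C)C)(C(C)C)C(C)C | intermediate
11 | 1-[2-{[5-geranyl-4-methoxy-2-(triisopropylsilyloxy)phenyl]methoxy}-4,6-bis(triisopropylsilyloxy)phenyl]ethanone | COc1cc(O[Si](C(C)C)(C(C)C)C(C)C)c(COc2cc(O[Si](C(C)C)(C(C)C)C(C)C)cc(O[Si](C(C)C)(C(C)C)C(C)C)c2C(C)=O)cc1C/C=C(\C)CCC=C(C)C | intermediate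
12 | 4,4,4-trifluoro-1-[2-{[5-geranyl-4-methoxy-2-(triisopropylsilyloxy)phenyl]methoxy}-4,6-bis(triisopropylsilyloxy)phenyl]butane-1,3-dione (not isolated) | COc1cc(O[Si](C(C)C)(C(C)C)C(C)C)c(COc2cc(O[Si](C(C)C)(C(C)C)C(C)C)cc(O[Si](C(C)C)(C(C)C)C(C)C)c2C(=O)CC(=O)C(F)(F)F)cc1C/C=C(\C)CCC=C(C)C | intermediate
13 | 2-diazo-1-[2-{[5-geranyl-4-methoxy-2-(triisopropylsilyloxy)phenyl]methoxy}-4,6-bis(triisopropylsilyloxy)phenyl]ethanone | COc1cc(O[Si](C(C)C)(C(C)C)C(C)C)c(COc2cc(O[Si](C(C)C)(C(C)C)C(C)C)cc(O[Si](C(C)C)(C(C)C)C(C)C)c2C(=O)C=[N+]=[N-])cc1C/C=C(\C)CCC=C(C)C | intermediate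
14 | (2S)-2-[5-geranyl-4-methoxy-2-(triisopropylsilyloxy)phenyl]-5,7-bis(triisopropylsilyloxy)-2,3-dihydro-4H-chromen-4-one | COc1cc(O[Si](C(C)C)(C(C)C)C(C)C)c([C@@H]2CC(=O)c3c(O[Si](C(C)C)(C(C)C)C(C)C)cc(O[Si](C(C)C)(C(C)C)C(C)C)cc3O2)cc1C/C=C(\C)CCC=C(C)C | intermediate
15 | Kuwanon U, (2S)-2-[5-geranyl-2-hydroxy-4-methoxyphenyl]-5,7-dihydroxy-2,3-dihydro-4H-chromen-4-one | COc1cc(O)c([C@@H]2CC(=O)c3c(O)cc(O)cc3O2)cc1C/C=C(\C)CCC=C(C)C | target

**Step count**

Total: 9 steps. Longest linear sequence: 8 steps (steps 1, 2, 3, 4, 6, 7, 8, 9); step 5 makes the ring A partner.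

**Steps most likely to fail**

1. Step 8. The carbenoid may attack the lone pair of O1 instead of the C–H bond (oxonium ylide, then [1,2]-benzyl shift to a benzofuranone), may cyclopropanate a geranyl alkene of a second molecule, or may discriminate poorly between the two enantiotopic hydrogens. Fallback: ring C is closed at O1–C2 instead. Setting out from ketone 10 and aldehyde 7, a pyrrolidine-mediated aldol condensation (MeCN, rt) would give (E)-1-[2-hydroxy-4,6-bis(triisopropylsilyloxy)phenyl]-3-[5-geranyl-4-methoxy-2-(triisopropylsilyloxy)phenyl]prop-2-en-1-one F1. Enantioselective intramolecular oxa-Michael addition of its free phenol under a quinidine- or quinine-derived bifunctional thiourea (whichever gives the 2S configuration; toluene, rt) would then give the flavanone and rejoin the route at 14, with preparative chiral HPLC of 14 to make up any shortfall in enantiomeric purity.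

2. Step 7. The ortho TIPS group may migrate from the phenol oxygen to the neighbouring enolate oxygen, or trifluoroacetylation of the enolate flanked by two ortho substituents may stay incomplete. Fallback: a route without any enolate. Setting out from 11, condensation with N,N-dimethylformamide dimethyl acetal (neat, 90 °C) would give the enaminone (E)-3-(dimethylamino)-1-[2-{[5-geranyl-4-methoxy-2-(triisopropylsilyloxy)phenyl]methoxy}-4,6-bis(triisopropylsilyloxy)phenyl]prop-2-en-1-one F2. Diazo transfer to the enamine carbon with 4-methylbenzenesulfonyl azide (MeCN, rt; cycloaddition and cycloreversion with loss of the sulfonyl formamidine) would then give the diazoketone and rejoin the route at 13.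

3. Step 6. Displacement at the hindered alkoxyphosphonium ion by the weakly acidic, chelated phenol may be slow, so that the hydrazide is alkylated instead or the benzyl cation attacks a carbon of the electron-rich ring A. Fallback: acid-catalysed imidate benzylation. Setting out from 8, Cl3CCN with catalytic DBU (CH2Cl2, 0 °C) would give [5-geranyl-4-methoxy-2-(triisopropylsilyloxy)phenyl]methyl 2,2,2-trichloroacetimidate F3. With phenol 10 and catalytic camphorsulfonic acid (CH2Cl2, −20 °C) this would transfer the dialkoxybenzyl group to the phenol oxygen and rejoin the route at 11.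

**Further compounds**

F1 | step 8 | (E)-1-[2-hydroxy-4,6-bis(triisopropylsilyloxy)phenyl]-3-[5-geranyl-4-methoxy-2-(triisopropylsilyloxy)phenyl]prop-2-en-1-one | COc1cc(O[Si](C(C)C)(C(C)C)C(C)C)c(/C=C/C(=O)c2c(O)cc(O[Si](C(C)C)(C(C)C)C(C)C)cc2O[Si](C(C)C)(C(C)C)C(C)C)cc1C/C=C(\C)CCC=C(C)C
F2 | step 7 | (E)-3-(dimethylamino)-1-[2-{[5-geranyl-4-methoxy-2-(triisopropylsilyloxy)phenyl]methoxy}-4,6-bis(triisopropylsilyloxy)phenyl]prop-2-en-1-one | COc1cc(O[Si](C(C)C)(C(C)C)C(C)C)c(COc2cc(O[Si](C(C)C)(C(C)C)C(C)C)cc(O[Si](C(C)C)(C(C)C)C(C)C)c2C(=O)/C=C/N(C)C)cc1C/C=C(\C)CCC=C(C)C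
F3 | step 6 | [5-geranyl-4-methoxy-2-(triisopropylsilyloxy)phenyl]methyl 2,2,2-trichloroacetimidate | COc1cc(O[Si](C(C)C)(C(C)C)C(C)C)c(COC(=N)C(Cl)(Cl)Cl)cc1C/C=C(\C)CCC=C(C)C
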